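**Retrosynthetic overview**
1. The strategy rests on ring A (C4a–C5–C6–C7–C8–C8a). It carries five substituents, with the C6 prenyl group between 5-OH and 7-OH and hydrogen only at C8. Ring A is built last, and only removal of the two B-ring MOM ethers follows.
2. Key disconnection: C8–C8a and C4a–C5. A 1-methoxy-2-prenyl-1,3-bis(silyloxy)butadiene supplies C5–C8. It adds across the C5=C6 alkene (future C4a=C8a) of an enantiopure monocyclic (S)-2-aryl-2,3-dihydropyran-4-one, which is ring C with C2 already set.
3. In the adduct, H-8a is not acidic and lies cis to the C4a substituent. That substituent must therefore activate the alkene and leave by a syn elimination, so the 5-iodopyranone is converted into the 5-(p-tolylsulfinyl)pyranone before the annulation.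
4. Ring C comes from an enantioselective hetero-Diels–Alder reaction of the geranylated B-ring aldehyde (5-bromovanillin + geranyl bromide) with 1-methoxy-3-silyloxybutadiene, followed by C5 iodination. The annulation diene comes from methyl acetoacetate and prenyl bromide.
5. Ring order: B (purchased arene), then C (hetero-Diels–Alder), then A (diene annulation and aromatisation).

Key step: step 11

Assumption 1: the (S)-BINOL–titanium catalyst is taken to direct attack to the Si face of the B-ring aldehyde, as it does with simple benzaldehydes, which gives 2S. Both ligand antipodes are commercial if the sense proves opposite.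
Assumption 2: the sulfur configuration of the sulfinylpyranone is left uncontrolled. Both sulfur epimers converge because sulfur is lost in the key step.

**Step 1**
Reactants: 1 5-bromovanillin
Product: 2 3-bromo-4,5-dihydroxybenzaldehyde
Conditions: BBr3 (2.2 equiv), CH2Cl2, −78 °C → rt; then H2O
Reagents that add atoms: none
Why: Lewis-acid aryl methyl ether cleavage, in which boron binds the guaiacol oxygens and bromide removes the methyl group by SN2, while the aldehyde is regenerated on hydrolysis and the aryl bromide is inert.

**Step 2**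
Reactants: 2 3-bromo-4,5-dihydroxybenzaldehyde
Product: 3 3-bromo-4,5-bis(methoxymethoxy)benzaldehyde
Conditions: MOMCl (2.6 equiv), iPr2NEt, CH2Cl2, 0 °C → rt
Reagents that add atoms: chloromethyl methyl ether, COCCl
Why: Williamson-type O-alkylation of both phenols by the reactive α-chloro ether under amine base gives base-stable acetal ethers that survive organometallic steps and later chelate the aryllithium.

**Step 3**
Reactants: 3 3-bromo-4,5-bis(methoxymethoxy)benzaldehyde
Product: 4 1-bromo-5-(dimethoxymethyl)-2,3-bis(methoxymethoxy)benzene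
Conditions: HC(OMe)3, PPTS (cat.), MeOH, rt; Et3N quench
Reagents that add atoms: trimethyl orthoformate, COC(OC)OC
Why: Acid-catalysed acetalisation driven by the orthoformate masks the aldehyde against n-BuLi, and PPTS at room temperature is too weak an acid to exchange aryl MOM ethers.

**Step 4**
Reactants: 4 1-bromo-5-(dimethoxymethyl)-2,3-bis(methoxymethoxy)benzene; 5 geranyl bromide
Product: 9 3-[(2E)-3,7-dimethylocta-2,6-dienyl]-4,5-bis(methoxymethoxy)benzaldehyde, via aryllithium 6 (not isolated), via arylcopper 7 (not isolated), via geranylated dimethyl acetal 8 (not isolated)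
Conditions: n-BuLi, THF, −78 °C; CuBr·SMe2, −78 → −40 °C; 5, −78 → 0 °C; then 1 M aq HCl, THF, rt (brief)
Reagents that add atoms: water, O
Why: Bromine–lithium exchange outruns ortho-metalation at −78 °C, transmetalation to copper followed by SN2 allylic substitution at the unhindered primary carbon of 5 keeps the E alkene, and the dilute-acid work-up hydrolyses only the much more labile benzaldehyde dimethyl acetal.

**Step 5**
Reactants: 9 geranylated aldehyde; 10 (E)-1-methoxy-3-(trimethylsilyloxy)buta-1,3-diene
Product: 12 (2S)-2-[3-geranyl-4,5-bis(methoxymethoxy)phenyl]-2,3-dihydro-4H-pyran-4-one, via silylated aldol adduct 11 (not isolated)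
Conditions: (S)-BINOL (20 mol %), Ti(OiPr)4 (10 mol %), 4 Å MS, Et2O, −20 °C; then TFA (cat.), CH2Cl2, 0 °C (brief)
Reagents that add atoms: none
Why: Catalytic enantioselective hetero-Diels–Alder reaction in its stepwise Mukaiyama aldol–cyclisation form, in which the chiral titanium binaphtholate blocks the Re face of the bound aldehyde so that the diene CH2 terminus attacks the Si face and sets C2 as S, and a short acid treatment closes ring C by oxa-Michael addition and loss of methanol.

**Step 6**
Reactants: 12 (2S)-2-aryl-2,3-dihydro-4H-pyran-4-one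
Product: 13 (2S)-2-[3-geranyl-4,5-bis(methoxymethoxy)phenyl]-5-iodo-2,3-dihydro-4H-pyran-4-one
Conditions: I2 (1.5 equiv), pyridine–CH2Cl2, 0 °C → rt, dark; aq Na2S2O3 work-up
Reagents that add atoms: iodine, II
Why: Iodine–pyridine α-iodination of an enone substitutes the nucleophilic C5 of the vinylogous ester irreversibly, whereas iodonium formation at the isolated trisubstituted alkenes is reversible without a trapping nucleophile, and exclusion of light avoids iodine-atom E/Z isomerisation of the geranyl chain.

**Step 7**
Reactants: 13 (2S)-5-iodopyranone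
Product: 15 (2S)-2-[3-geranyl-4,5-bis(methoxymethoxy)phenyl]-5-(p-tolylsulfinyl)-2,3-dihydro-4H-pyran-4-one, via alkenylmagnesium chloride 14 (not isolated)
Conditions: iPrMgCl·LiCl (1.05 equiv), THF, −78 → −40 °C; methyl p-toluenesulfinate, −78 → −30 °C; aq NH4Cl at −30 °C
Reagents that add atoms: methyl p-toluenesulfinate, COS(=O)c1ccc(C)cc1
Why: Iodine–magnesium exchange on the acceptor-substituted alkenyl iodide is faster at low temperature than carbonyl addition or C3 deprotonation, ring-held β-alkoxy alkenylmagnesium species of this kind resist β-elimination below about −30 °C, and substitution at sulfur of the sulfinate ester (Andersen-type sulfoxide synthesis) installs the sulfinyl group without an oxidant that could touch the alkenes, the new sulfur stereocentre being left uncontrolled because step 11 removes it.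

**Step 8**
Reactants: 16 methyl acetoacetate; 17 prenyl bromide
Product: 18 methyl 2-acetyl-5-methylhex-4-enoate (racemic)
Conditions: K2CO3, acetone, reflux (16 in excess)
Reagents that add atoms: none
Why: C-alkylation of the stabilised β-keto ester enolate by SN2 at the primary allylic bromide, with excess 16 suppressing dialkylation.

**Step 9**
Reactants: 18 methyl 2-acetyl-5-methylhex-4-enoate
Product: 19 methyl 5-methyl-2-[1-(trimethylsilyloxy)ethylidene]hex-4-enoate (E/Z mixture)
Conditions: TMSCl, Et3N, toluene, rt
Reagents that add atoms: chlorotrimethylsilane, C[Si](C)(C)Cl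
Why: Soft enolisation and O-silylation of the β-keto ester gives the β-silyloxy enoate, the standard first stage in making 1,3-bis(silyloxy)dienes.

**Step 10**
Reactants: 19 β-silyloxy enoate
Product: 21 1-methoxy-2-(3-methylbut-2-enyl)-1,3-bis(trimethylsilyloxy)buta-1,3-diene, via lithium dienolate 20 (not isolated)
Conditions: LDA, THF, −78 °C; TMSCl, −78 °C → rt; filtered under argon and used crude
Reagents that add atoms: chlorotrimethylsilane, C[Si](C)(C)Cl
Why: Kinetic γ-deprotonation at the only vinylogously acidified position (the C4 methyl group) and O-silylation of the dienolate give the silyl ketene acetal diene, whose acetal geometry does not matter.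

**Step 11**
Reactants: 15 (2S)-5-(p-tolylsulfinyl)pyranone; 21 1-methoxy-2-prenyl-1,3-bis(trimethylsilyloxy)butadiene
Product: 25 (2S)-3',4'-di-O-methoxymethyl derivative of the target, via cis-fused cycloadduct 22 (not isolated), via dihydroarene 23 (not isolated), via bis-silyl ether 24 (not isolated)
Conditions: 21 (2.5 equiv), Eu(fod)3 (10 mol %), toluene, 0 → 60 °C; then MeOH, PPTS (cat.), rt
Reagents that add atoms: none
Why: Proposed new method: the sulfinyl and C4 carbonyl oxygens, chelated by the mild europium Lewis acid, make C8a of 15 strongly electrophilic, so the unsubstituted CH2 terminus of 21 (its most nucleophilic carbon) bonds there (C8–C8a) and the ketene acetal carbon bonds to C4a (C4a–C5), either in one asynchronous normal-demand [4+2] cycloaddition or as a vinylogous Mukaiyama–Michael addition followed by 6-exo-trig collapse of the sulfinyl-stabilised enolate on the O-silylated ester carbon, and both modes close ring A as the cis-fused adduct 22. In 22 the sulfinyl group on C4a and H-8a lie on the same face, so p-toluenesulfenic acid leaves by a thermal syn (Ei) elimination to give 23, after which ionisation of the C5 methoxy group and loss of one H-8 give arene 24, and methanolysis of the two aryl silyl ethers gives 25. The closest known reaction types are the cycloaddition–sulfoxide pyrolysis sequences of sulfinylquinones, the aromatising annulations of 1,1,3-trioxygenated dienes with haloquinones, and the cycloadditions of 3-acyl-, 3-cyano- and 3-sulfinylchromones, but a monocyclic dihydropyranone has not been used in this way. Two selectivities are needed: regiochemistry, which the donor pattern of the diene matched to the enone polarity secures and which fixes 5-O, 6-prenyl, 7-O and 8-H with no 6/8 ambiguity, and loss of the C4a substituent rather than O1, which is secured because C4a bears no hydrogen (no E1cB expulsion of O1), the medium stays neutral, and the Ei path does not depend on the non-acidic H-8a, whereas a halide on C4a would need an anti E2 that the cis adduct cannot offer and could depart as a halonium ion once O1 ionises. The stereocentres created at C4a, C5 and C8a and the one at sulfur are all erased on aromatisation, so facial selectivity is irrelevant. C2 is untouched because neither the C2–O1 bond nor a C3 enolate is engaged.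

**Step 12**
Reactants: 25 (2S)-3',4'-di-O-methoxymethyl derivative of the target
Product: 26 target
Conditions: 3 M aq HCl–MeOH, rt → 40 °C, argon
Reagents that add atoms: none
Why: Acid-catalysed acetal exchange to methanol frees the catechol under conditions long used on prenylated flavonoids, mild enough to avoid chroman formation from the ortho-prenyl and ortho-geranyl phenols and acidic enough to avoid the base-induced flavanone–chalcone equilibrium that would racemise C2.

**Compound list**
1 | 5-bromovanillin | COc1cc(C=O)cc(Br)c1O | starting material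
2 | 3-bromo-4,5-dihydroxybenzaldehyde | O=Cc1cc(O)c(O)c(Br)c1 | intermediate
3 | 3-bromo-4,5-bis(methoxymethoxy)benzaldehyde | COCOc1cc(C=O)cc(Br)c1OCOC | intermediate
4 | 1-bromo-5-(dimethoxymethyl)-2,3-bis(methoxymethoxy)benzene | COCOc1cc(C(OC)OC)cc(Br)c1OCOC | intermediate
5 | geranyl bromide | CC(C)=CCC/C(C)=C/CBr | starting material
6 | 5-(dimethoxymethyl)-2,3-bis(methoxymethoxy)phenyllithium (not isolated) | COCOc1cc(C(OC)OC)cc([Li])c1OCOC | intermediate
7 | 5-(dimethoxymethyl)-2,3-bis(methoxymethoxy)phenylcopper (not isolated) | COCOc1cc(C(OC)OC)cc([Cu])c1OCOC | intermediate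
8 | 3-geranyl-4,5-bis(methoxymethoxy)benzaldehyde dimethyl acetal (not isolated) | CC(C)=CCC/C(C)=C/Cc1cc(C(OC)OC)cc(OCOC)c1OCOC | intermediate
9 | 3-[(2E)-3,7-dimethylocta-2,6-dienyl]-4,5-bis(methoxymethoxy)benzaldehyde | CC(C)=CCC/C(C)=C/Cc1cc(C=O)cc(OCOC)c1OCOC | intermediate
10 | (E)-1-methoxy-3-(trimethylsilyloxy)buta-1,3-diene | CO/C=C/C(=C)O[Si](C)(C)C | starting material
11 | (5S,1E)-5-aryl-1-methoxy-5-(trimethylsilyloxy)pent-1-en-3-one, aryl = 3-geranyl-4,5-bis(methoxymethoxy)phenyl (not isolated) | CC(C)=CCC/C(C)=C/Cc1cc([C@H](CC(=O)/C=C/OC)O[Si](C)(C)C)cc(OCOC)c1OCOC | intermediate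
12 | (2S)-2-[3-geranyl-4,5-bis(methoxymethoxy)phenyl]-2,3-dihydro-4H-pyran-4-one | CC(C)=CCC/C(C)=C/Cc1cc([C@@H]2CC(=O)C=CO2)cc(OCOC)c1OCOC | intermediate
13 | (2S)-2-[3-geranyl-4,5-bis(methoxymethoxy)phenyl]-5-iodo-2,3-dihydro-4H-pyran-4-one | CC(C)=CCC/C(C)=C/Cc1cc([C@@H]2CC(=O)C(I)=CO2)cc(OCOC)c1OCOC | intermediate
14 | (2S)-2-aryl-4-oxo-2,3-dihydro-4H-pyran-5-ylmagnesium chloride (not isolated) | CC(C)=CCC/C(C)=C/Cc1cc([C@@H]2CC(=O)C([Mg]Cl)=CO2)cc(OCOC)c1OCOC | intermediate
15 | (2S)-2-[3-geranyl-4,5-bis(methoxymethoxy)phenyl]-5-(p-tolylsulfinyl)-2,3-dihydro-4H-pyran-4-one (both sulfur epimers) | CC(C)=CCC/C(C)=C/Cc1cc([C@@H]2CC(=O)C(S(=O)c3ccc(C)cc3)=CO2)cc(OCOC)c1OCOC | intermediate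
16 | methyl acetoacetate | COC(=O)CC(C)=O | starting material
17 | prenyl bromide | CC(C)=CCBr | starting material
18 | methyl 2-acetyl-5-methylhex-4-enoate (racemic) | COC(=O)C(CC=C(C)C)C(C)=O | intermediate
19 | methyl 5-methyl-2-[1-(trimethylsilyloxy)ethylidene]hex-4-enoate (E/Z mixture) | COC(=O)C(CC=C(C)C)=C(C)O[Si](C)(C)C | intermediate
20 | lithium dienolate of 19 (not isolated) | [Li]OC(OC)=C(CC=C(C)C)C(=C)O[Si](C)(C)C | intermediate
21 | 1-methoxy-2-(3-methylbut-2-enyl)-1,3-bis(trimethylsilyloxy)buta-1,3-diene | C=C(O[Si](C)(C)C)C(CC=C(C)C)=C(OC)O[Si](C)(C)C | intermediate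
22 | cis-fused cycloadduct: 4a-sulfinyl, 5-methoxy-5,7-bis(silyloxy), 6-prenyl, 6,7-ene; only C2 defined, the other centres are transient mixtures (not isolated) | CC(C)=CCC/C(C)=C/Cc1cc([C@@H]2CC(=O)C3(S(=O)c4ccc(C)cc4)C(O2)CC(O[Si](C)(C)C)=C(CC=C(C)C)C3(OC)O[Si](C)(C)C)cc(OCOC)c1OCOC | intermediate
23 | 5,8-dihydroarene after sulfenic acid loss, with C4a=C8a restored (not isolated) | CC(C)=CCC/C(C)=C/Cc1cc([C@@H]2CC(=O)C3=C(O2)CC(O[Si](C)(C)C)=C(CC=C(C)C)C3(OC)O[Si](C)(C)C)cc(OCOC)c1OCOC | intermediate
24 | (2S)-5,7-bis(trimethylsilyloxy)-6-prenylflavanone with B-ring MOM ethers (not isolated) | CC(C)=CCC/C(C)=C/Cc1cc([C@@H]2CC(=O)c3c(cc(O[Si](C)(C)C)c(CC=C(C)C)c3O[Si](C)(C)C)O2)cc(OCOC)c1OCOC | intermediate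
25 | (2S)-3',4'-di-O-methoxymethyl derivative of the target | CC(C)=CCC/C(C)=C/Cc1cc([C@@H]2CC(=O)c3c(cc(O)c(CC=C(C)C)c3O)O2)cc(OCOC)c1OCOC | intermediate
26 | target, (2S) | CC(C)=CCC/C(C)=C/Cc1cc([C@@H]2CC(=O)c3c(cc(O)c(CC=C(C)C)c3O)O2)cc(O)c1O | target

**Step count**
Total steps: 12. Longest linear sequence: 9 (steps 1–7, 11, 12). The diene branch (steps 8–10) joins at step 11.

**Steps most likely to fail**

**1. Step 11 (new method).**
- The push–pull alkene may be too unreactive.
- The process may stall after the first C–C bond through silyl transfer.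
- The ketene acetal may silylate the sulfoxide oxygen and consume it in a Pummerer-type way.
- Species derived from the sulfenic acid may sulfenylate the new electron-rich ring.

The fallback uses known chemistry, sets out from 9 and 17, and comes back at 26. Commercial 2,4,6-trihydroxyacetophenone is C-prenylated with 17 (aq KOH) to 2,4,6-trihydroxy-3-prenylacetophenone F1. This is protected (MOMCl, iPr2NEt) as 2-hydroxy-4,6-bis(methoxymethoxy)-3-prenylacetophenone F2. Claisen–Schmidt condensation of F2 with 9 (KOH, EtOH) gives the tetra-MOM chalcone F3. Removal of all four MOM groups (HCl, MeOH) gives the pentahydroxychalcone F4. Oxa-Michael cyclisation (NaOAc, EtOH, reflux, argon) then gives the racemic target F5 together with the 8-prenyl regioisomer F6. Chromatography removes the regioisomer, and preparative HPLC on a chiral phase delivers the 2S enantiomer 26. This path gives up the regiocontrol and the absolute control of the main route.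

**2. Step 7.**
- The Grignard reagent may add to or deprotonate the pyranone.
- The magnesiated species may ring-open by β-elimination.
- Organomagnesium may add in conjugate fashion to the very electrophilic product.
- Magnesium methoxide may open ring C at C2–O1.

The fallback sets out from 13 and comes back at 15. It replaces polar organometallic chemistry by catalysis followed by selective oxidation. Palladium-catalysed C–S coupling with 4-methylbenzenethiol (Pd2(dba)3, Xantphos, iPr2NEt, dioxane, 60 °C) gives the 5-(p-tolylthio)pyranone F7. This is oxidised at sulfur only with 2-(phenylsulfonyl)-3-phenyloxaziridine (CH2Cl2, rt), a reagent that leaves trisubstituted alkenes alone at that temperature.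

**3. Step 6.**
- The geranyl alkenes may be attacked competitively (iodofunctionalisation or cation–olefin cyclisation).
- Iodine may catalyse E/Z isomerisation.

The fallback sets out from 9, comes back at 15, and avoids both electrophilic halogen and the Grignard step. A Mukaiyama aldol reaction of 9 with 1-(tert-butylthio)-1-(trimethylsilyloxy)ethene uses the same (S)-BINOL–titanium catalyst. After desilylating work-up it gives S-tert-butyl (3S)-3-aryl-3-hydroxypropanethioate F8. Lithiated methyl p-tolyl sulfoxide (3 equiv, THF, −78 °C) converts F8 into the δ-hydroxy-β-keto sulfoxide F9. Condensation with DMF dimethyl acetal gives the enaminone F10, which closes on silica gel or with acetic acid to 15 by O-addition and loss of the amine. This parallels the standard chromone synthesis from β-keto sulfoxides.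

**Further compounds**
F1 | step 11 | 1-[2,4,6-trihydroxy-3-(3-methylbut-2-enyl)phenyl]ethanone | CC(=O)c1c(O)cc(O)c(CC=C(C)C)c1O
F2 | step 11 | 1-[2-hydroxy-4,6-bis(methoxymethoxy)-3-(3-methylbut-2-enyl)phenyl]ethanone | CC(=O)c1c(O)c(CC=C(C)C)c(OCOC)cc1OCOC
F3 | step 11 | (E)-2'-hydroxy-3,4,4',6'-tetrakis(methoxymethoxy)-5-geranyl-3'-prenylchalcone | CC(C)=CCC/C(C)=C/Cc1cc(/C=C/C(=O)c2c(O)c(CC=C(C)C)c(OCOC)cc2OCOC)cc(OCOC)c1OCOC
F4 | step 11 | (E)-2',3,4,4',6'-pentahydroxy-5-geranyl-3'-prenylchalcone | CC(C)=CCC/C(C)=C/Cc1cc(/C=C/C(=O)c2c(O)cc(O)c(CC=C(C)C)c2O)cc(O)c1O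
F5 | step 11 | racemic target | CC(C)=CCC/C(C)=C/Cc1cc(C2CC(=O)c3c(cc(O)c(CC=C(C)C)c3O)O2)cc(O)c1O
F6 | step 11 | racemic 8-prenyl regioisomer of the target | CC(C)=CCC/C(C)=C/Cc1cc(C2CC(=O)c3c(O)cc(O)c(CC=C(C)C)c3O2)cc(O)c1O
F7 | step 7 | (2S)-2-[3-geranyl-4,5-bis(methoxymethoxy)phenyl]-5-(p-tolylthio)-2,3-dihydro-4H-pyran-4-one | CC(C)=CCC/C(C)=C/Cc1cc([C@@H]2CC(=O)C(Sc3ccc(C)cc3)=CO2)cc(OCOC)c1OCOC
F8 | step 6 | S-tert-butyl (3S)-3-[3-geranyl-4,5-bis(methoxymethoxy)phenyl]-3-hydroxypropanethioate | CC(C)=CCC/C(C)=C/Cc1cc([C@H](CC(=O)SC(C)(C)C)O)cc(OCOC)c1OCOC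
F9 | step 6 | (4S)-4-[3-geranyl-4,5-bis(methoxymethoxy)phenyl]-4-hydroxy-1-(p-tolylsulfinyl)butan-2-one | CC(C)=CCC/C(C)=C/Cc1cc([C@H](CC(=O)CS(=O)c2ccc(C)cc2)O)cc(OCOC)c1OCOC
F10 | step 6 | (5S)-5-aryl-1-(dimethylamino)-5-hydroxy-2-(p-tolylsulfinyl)pent-1-en-3-one | CC(C)=CCC/C(C)=C/Cc1cc([C@H](CC(=O)C(=CN(C)C)S(=O)c2ccc(C)cc2)O)cc(OCOC)c1OCOC
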